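**Assumption:** The target SMILES has no stereocentre and no stereogenic axis, because each ring carries two identical ortho OMe groups. Apteniol E is therefore achiral, so the "single enantiomer" requirement is met automatically and no step needs stereocontrol.

## Retrosynthetic overview
1. The target is a C2-symmetric diacid, so both CH2CH2CO2H arms are disconnected at once to the symmetric dialdehyde 3 (two-directional C2 homologation).
2. Dialdehyde 3 is disconnected at the central tetra-ortho-substituted Ar–O–Ar bond to syringaldehyde (O-nucleophile) and 4-bromo-3,5-dimethoxybenzaldehyde (para-CHO-activated electrophile).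
3. No rings are formed. Both arene rings are purchased with all four OMe groups in place.
4. Forward order: C–O coupling first, while the CHO group still activates the bromide, then both side chains in one operation.

## Route

**Step 1**
Reactants: 1, syringaldehyde (4-hydroxy-3,5-dimethoxybenzaldehyde, 1.5 equiv); 2, 4-bromo-3,5-dimethoxybenzaldehyde (1.0 equiv)
Product: 3, 4,4'-oxybis(3,5-dimethoxybenzaldehyde) (C18H18O7)
Conditions: CuI (0.5 equiv), picolinic acid (1.0 equiv), Cs2CO3 (2.5 equiv), 4 Å MS, DMSO, Ar, 120 °C, 36 h. Excess 1 is removed with a dilute NaOH wash, then 3 is crystallised.
Reagents that add atoms: none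
Why: This is a ligand-accelerated Ullmann diaryl ether synthesis (HBr lost to the base) in which the para-formyl group activates the C–Br bond of 2, the flanking OMe oxygens can pre-coordinate copper, C–O reductive elimination is helped rather than hindered by ortho bulk, and the non-enolisable aldehydes and aryl methyl ethers survive anhydrous carbonate/DMSO; no stereocentre is created.

**Step 2**
Reactants: 3, 4,4'-oxybis(3,5-dimethoxybenzaldehyde); 4, Meldrum's acid (2,2-dimethyl-1,3-dioxane-4,6-dione, 2.4 equiv)
Product: 5, apteniol E, 3,3'-[oxybis(3,5-dimethoxy-4,1-phenylene)]dipropanoic acid (C22H26O9)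
Conditions: HCO2H/Et3N (5:2, TEAF, as solvent), rt 1 h, then 100 °C, 6–8 h until gas evolution stops. Pour onto ice/2 M HCl, filter, and recrystallise from aq. EtOH. Formic acid is the hydride source and contributes only hydrogen. The balance per arm is ArCHO + C6H8O4 + HCO2H → ArCH2CH2CO2H + acetone + 2 CO2.
Reagents that add atoms:
- Meldrum's acid, CC1(C)OC(=O)CC(=O)O1
- water, O

Why: This is a two-directional one-pot Knoevenagel condensation, formate conjugate hydride reduction and hydrolytic decarboxylation, in which each ArCHO forms an arylidene Meldrum's acid electrophilic enough to accept hydride from formate without a metal, the water released in the condensation opens the resulting benzyl Meldrum's acid, which loses acetone and CO2 at 100 °C to leave ArCH2CH2CO2H (the new CH2–CO2H unit comes from C5/C4 of Meldrum's acid), and the diaryl ether and OMe groups are inert (Et3N is tertiary, so no Leuckart amination occurs); no stereocentre is created.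

## Compound list
1 | Syringaldehyde (4-hydroxy-3,5-dimethoxybenzaldehyde, CAS 134-96-3) | COc1cc(C=O)cc(OC)c1O | starting material
2 | 4-Bromo-3,5-dimethoxybenzaldehyde (CAS 31558-40-4) | COc1cc(C=O)cc(OC)c1Br | starting material
3 | 4,4'-Oxybis(3,5-dimethoxybenzaldehyde) | COc1cc(C=O)cc(OC)c1Oc1c(OC)cc(C=O)cc1OC | intermediate
4 | Meldrum's acid (2,2-dimethyl-1,3-dioxane-4,6-dione, CAS 2033-24-1) | CC1(C)OC(=O)CC(=O)O1 | starting material
5 | Apteniol E (achiral) | COc1cc(CCC(=O)O)cc(OC)c1Oc1c(OC)cc(CCC(=O)O)cc1OC | target

## Summary
Total step count: 2. Longest linear sequence: 2.

The route has only two steps, so the third entry below is a second, independent failure mode of step 1.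

**Most likely failures and fallbacks**
1. **Step 1, steric failure.** The tetra-ortho-substituted C–O bond may not form, giving hydrodebromination or no conversion.
   - Fallback: drop copper and use metal-free ligand coupling at iodine(III).
   - Convert 2 to the 4-iodoarene by Cu/NaI halogen exchange, with the CHO masked as its acetal during oxidation.
   - Form the aryl(2,4,6-trimethoxyphenyl)iodonium tosylate with mCPBA, TsOH and 1,3,5-trimethoxybenzene.
   - O-arylate the phenoxide of 1 with t-BuOK or K2CO3 in toluene. This reaction is promoted by ortho substituents and transfers the less electron-rich aryl group selectively.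
2. **Step 2, incomplete double cascade.** The reaction may give mono-homologated material or stall at the bis(benzyl Meldrum's acid).
   - Fallback: run the sequence in stages, which adds one step.
   - A double Knoevenagel–Doebner reaction (malonic acid, pyridine, cat. piperidine, 95 °C) gives the isolable bis-(E)-cinnamic acid, OC(=O)/C=C/c1cc(OC)c(Oc2c(OC)cc(/C=C/C(=O)O)cc2OC)c(OC)c1.
   - Hydrogenation (H2, 1 atm, 10% Pd/C, MeOH/THF) then gives 5.
3. **Step 1, electronic failure.** The phenoxide of 1 is deactivated by its own para-CHO and may be too poor a nucleophile or Cu ligand.
   - Fallback: abandon the symmetric dialdehyde and install one arm before coupling.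
   - Convert sinapic acid to methyl dihydrosinapate, an electron-rich phenol, with H2/Pd-C and then MeOH/H+.
   - Couple this phenol with 2, homologate the single remaining CHO as in step 2, and saponify with LiOH.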